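**Retrosynthetic overview**
- The target is an unsymmetrical C6–C6' biaryl of two 7,8,4'-trihydroxyflavan-3,4-diols: an all-cis (2R,3R,4R) half and its C4 epimer (2R,3R,4S). The last C–C bond is made by Suzuki–Miyaura coupling of a 6-bromo half with a 6-boronate half, both drawn from one 6-bromo all-cis diol.
- The strategy rests on the contiguous C2(aryl)–C3(OH)–C4(OH) triad of each pyran ring C. It is the saturated form of the flat C2=C3–C4=O unit of a 3-hydroxyflavone, so delivery of two H2 to one face sets all three centres. The 4S centre comes from invertive substitution at benzylic C4 in one portion only.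
- Ring order: rings A and B are bought (gallacetophenone, 4-benzyloxybenzaldehyde) and joined by Claisen–Schmidt condensation. Ring C closes at O1–C2 in the Algar–Flynn–Oyamada step. Afterwards only temporary carbonate and sulfate rings are made.
- All phenols stay benzylated until the end. Carbonate and esters are removed by methanolysis, then the six benzyl ethers by neutral hydrogenolysis.

Key step: step 4

Assumption: the sense of induction of the Ru–NHC catalyst on a flavonol cannot be predicted, so the ligand antipode that gives 2R is fixed by a pilot run on both antipodes. The CIP label at C3 changes from R to S whenever O4 carries an acyl or sulfur group (C4 then outranks C2), with no change in geometry.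

**Route**

Step 1
Reactants: 1 2,3,4-trihydroxyacetophenone (gallacetophenone)
Product: 2 3,4-bis(benzyloxy)-2-hydroxyacetophenone
Conditions: BnBr (2.05 equiv), K2CO3 (2.2 equiv), DMF, rt
Reagents that add atoms: benzyl bromide, BrCc1ccccc1
Why: Williamson etherification; the 2-OH is tied up in a hydrogen bond to the acetyl carbonyl and is the least nucleophilic phenol, so two equivalents of benzyl bromide should alkylate only O3 and O4.

Step 2
Reactants: 2 3,4-bis(benzyloxy)-2-hydroxyacetophenone; 3 4-benzyloxybenzaldehyde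
Product: 4 (E)-2'-hydroxy-3',4',4-tris(benzyloxy)chalcone
Conditions: KOH (50% aq), EtOH/THF, rt
Reagents that add atoms: none
Why: Claisen–Schmidt condensation of the methyl ketone enolate with the non-enolisable aldehyde, followed by E1cB dehydration, should give the conjugated (E)-enone carrying rings A and B.

Step 3
Reactants: 4 (E)-2'-hydroxy-3',4',4-tris(benzyloxy)chalcone
Product: 6 7,8,4'-tri-O-benzylflavonol [7,8-bis(benzyloxy)-2-(4-benzyloxyphenyl)-3-hydroxy-4H-chromen-4-one], via trans-dihydroflavonol 5 (not isolated)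
Conditions: H2O2 (30% aq), NaOH (aq), MeOH/THF, 0 °C to rt
Reagents that add atoms: hydrogen peroxide, OO
Why: Algar–Flynn–Oyamada reaction; alkaline peroxide closes ring C at O1–C2 by oxa-Michael addition with α-hydroxylation to the dihydroflavonol 5, which is dehydrogenated in the same flask to the flavonol, and the absence of a 6'-substituent disfavours the aurone pathway.

Step 4
Reactants: 6 7,8,4'-tri-O-benzylflavonol
Product: 8 (2R,3R,4R)-7,8,4'-tris(benzyloxy)flavan-3,4-diol (2,3-cis-3,4-cis), via cis-ketol 7 (not isolated)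
Conditions: [Ru(cod)(2-methylallyl)2] (5 mol%), SINpEt·HBF4 (10 mol%, antipode giving 2R), KOtBu (12 mol%), hexane, 70 °C; then 6, H2 (100 bar), toluene, 30 °C
Reagents that add atoms: none
Why: Proposed new method: a chiral ruthenium–NHC hydride (divalent ruthenium) is expected to bind the flavonol through its 3-O/4-C=O chelate, which presents one enantioface of the flat pyranone to the metal; hydride goes to C2 and the second hydrogen to C3 on the same face, giving the 2,3-cis ketol 7. The C4 carbonyl of 7 is then reduced from the same open face, anti to the now cofacial 2-aryl and 3-hydroxyl groups and faster than the ketol can enolise, so the 4-OH also ends cis. The closest known reaction types are the enantioselective Ru–NHC hydrogenation of flavones and chromones to cis-flavan-4-ols and the heterogeneous hydrogenation of flavonols to racemic 2,3-cis-3,4-cis-flavan-3,4-diols. No ring is closed in this step. C2 and C3 are set by the catalyst through syn addition of H2 (ligand antipode chosen for 2R), and C4 by substrate control relayed from C2 and C3. The step needs enantiofacial selectivity and all-cis diastereoselectivity; the planarity of the chromone, the chelating 3-OH/4-C=O pair and the inertness of benzyl ethers to homogeneous ruthenium hydrogenation should secure them.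

Step 5
Reactants: 8 (2R,3R,4R)-7,8,4'-tris(benzyloxy)flavan-3,4-diol
Product: 9 (2R,3R,4R)-6-bromo-7,8,4'-tris(benzyloxy)flavan-3,4-diol
Conditions: NBS (1.0 equiv), DMF, −10 °C, dark
Reagents that add atoms: N-bromosuccinimide, O=C1CCC(=O)N1Br
Why: Electrophilic aromatic bromination at C6, the only position of ring A that is para to O1 and ortho to the 7-benzyloxy group; C5 is activated only by the twisted central 8-alkoxy group and ring B by a single ether oxygen, and the stereocentres are not touched.

Compound 9 is divided between steps 6 and 7.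

Step 6
Reactants: 9 (2R,3R,4R)-6-bromo-7,8,4'-tris(benzyloxy)flavan-3,4-diol
Product: 10 6-bromo-7,8,4'-tris(benzyloxy)-2,3-cis-3,4-cis-flavan-3,4-diyl cyclic carbonate (configuration as in 9)
Conditions: CDI (1.5 equiv), DMAP (cat.), THF, rt to 45 °C
Reagents that add atoms: 1,1'-carbonyldiimidazole, O=C(n1ccnc1)n1ccnc1
Why: Carbonylation of the cis-vicinal diol closes the cis-fused five-membered carbonate with retention at C3 and C4, masking both hydroxyls and taming the ionisable benzylic C4–O bond for the coupling.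

Step 7
Reactants: 9 (2R,3R,4R)-6-bromo-7,8,4'-tris(benzyloxy)flavan-3,4-diol
Product: 12 6-bromo-7,8,4'-tris(benzyloxy)-2,3-cis-3,4-cis-flavan-3,4-diyl cyclic sulfate (configuration as in 9), via cyclic sulfite 11 (not isolated)
Conditions: SOCl2, Et3N, CH2Cl2, −20 to 0 °C; then RuCl3·3H2O (1 mol%), NaIO4 (1.5 equiv), MeCN/CH2Cl2/H2O, 0 °C, 15 min
Reagents that add atoms: thionyl chloride, O=S(Cl)Cl; sodium periodate, [Na+].[O-]I(=O)(=O)=O
Why: Cyclic sulfite formation followed by RuO4-catalysed oxidation at sulfur (cyclic sulfate method); no C–O bond is broken so the configuration is kept, and the oxidation at sulfur takes minutes at 0 °C, which should outpace attack on benzyl ethers or the bromo-deactivated arene.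

Step 8
Reactants: 12 cyclic sulfate of 9
Product: 14 (2R,3S,4S)-6-bromo-7,8,4'-tris(benzyloxy)-3-hydroxyflavan-4-yl benzoate (2,3-cis-3,4-trans), via sulfate monoester salt 13 (not isolated)
Conditions: Bu4N(O2CPh) (1.2 equiv), THF, 0 °C to rt; then H2SO4 (cat.), H2O (1.5 equiv), THF, rt
Reagents that add atoms: tetrabutylammonium benzoate, CCCC[N+](CCCC)(CCCC)CCCC.[O-]C(=O)c1ccccc1
Why: SN2 opening of the cyclic sulfate by benzoate at the benzylic, more electrophilic C4 from the face opposite the leaving oxygen inverts C4 (trans-diaxial opening), and the 3-O-sulfate monoester is then hydrolysed with S–O cleavage, so C3 is retained.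

Step 9
Reactants: 14 (2R,3S,4S)-6-bromo-7,8,4'-tris(benzyloxy)-3-hydroxyflavan-4-yl benzoate
Product: 15 (2R,3S,4S)-3-acetoxy-6-bromo-7,8,4'-tris(benzyloxy)flavan-4-yl benzoate
Conditions: Ac2O, pyridine, DMAP (cat.), CH2Cl2, rt
Reagents that add atoms: acetic anhydride, CC(=O)OC(C)=O
Why: DMAP-catalysed acylation of the axial secondary 3-OH; capping it removes a free hydroxyl and any acyl migration from the two palladium steps.

Step 10
Reactants: 15 (2R,3S,4S)-3-acetoxy-6-bromo-7,8,4'-tris(benzyloxy)flavan-4-yl benzoate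
Product: 16 (2R,3S,4S)-3-acetoxy-7,8,4'-tris(benzyloxy)-6-(4,4,5,5-tetramethyl-1,3,2-dioxaborolan-2-yl)flavan-4-yl benzoate
Conditions: B2pin2 (1.5 equiv), Pd(dppf)Cl2 (5 mol%), KOAc (3 equiv), 1,4-dioxane, 85 °C
Reagents that add atoms: bis(pinacolato)diboron, CC1(C)OB(OC1(C)C)B1OC(C)(C)C(C)(C)O1
Why: Miyaura borylation; zerovalent palladium inserts into the aryl C–Br bond, acetate assists transmetalation with B2pin2, and KOAc is too weak a base to cleave the esters or to trigger homocoupling.

Step 11
Reactants: 10 6-bromo all-cis cyclic carbonate; 16 6-pinacolboronate of the 3,4-trans half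
Product: 17 protected C6–C6' biflavan (all-cis half as 3,4-cyclic carbonate; 3,4-trans half as 3-O-acetate 4-O-benzoate; six benzyl ethers)
Conditions: Pd(OAc)2 (5 mol%), SPhos (10 mol%), K3PO4 (2 equiv), toluene/H2O (10:1), 70 °C
Reagents that add atoms: none
Why: Suzuki–Miyaura cross-coupling forms the C6–C6' bond; the electron-rich, mono-ortho-substituted bromide calls for the bulky electron-rich SPhos ligand, the biaryl has only two ortho substituents so no stable atropisomer arises, and the biphasic phosphate medium should spare carbonate and esters.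

Step 12
Reactants: 17 protected C6–C6' biflavan
Product: 18 7,8,4',7',8',4''-hexakis(benzyloxy)-6,6'-biflavan-3,4,3',4'-tetraol, (2R,3R,4R) half and (2R,3R,4S) half
Conditions: NaOMe (0.3 equiv), MeOH/THF, 0 °C to rt
Reagents that add atoms: none
Why: Zemplén-type transesterification removes the cyclic carbonate, the acetate and the benzoate by acyl–oxygen cleavage, so C3 and C4 of both halves keep their configuration, and with every phenol still benzylated no quinone methide can form under base.

Step 13
Reactants: 18 hexa-O-benzyl biflavan tetraol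
Product: 19 target CNP0121763.1, (2R,3R,4R)-6-[(2R,3R,4S)-3,4,7,8-tetrahydroxy-2-(4-hydroxyphenyl)chroman-6-yl]-2-(4-hydroxyphenyl)chroman-3,4,7,8-tetraol
Conditions: H2 (1 atm), Pd/C (10%), THF/MeOH, rt; filtration under Ar, freeze-drying
Reagents that add atoms: none
Why: Catalytic hydrogenolysis of the six aryl benzyl ethers under neutral conditions; aryl O–benzyl bonds should cleave well before the secondary benzylic C4–OH and C2–O1 bonds when no acid is present, and the reaction is stopped after uptake of six equivalents of hydrogen.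

**Compound list**
1 | 2,3,4-trihydroxyacetophenone (gallacetophenone) | CC(=O)c1ccc(O)c(O)c1O | starting material
2 | 3,4-bis(benzyloxy)-2-hydroxyacetophenone | CC(=O)c1ccc(OCc2ccccc2)c(OCc2ccccc2)c1O | intermediate
3 | 4-benzyloxybenzaldehyde | O=Cc1ccc(OCc2ccccc2)cc1 | starting material
4 | (E)-2'-hydroxy-3',4',4-tris(benzyloxy)chalcone | O=C(/C=C/c1ccc(OCc2ccccc2)cc1)c1ccc(OCc2ccccc2)c(OCc2ccccc2)c1O | intermediate
5 | (±)-trans-7,8-bis(benzyloxy)-2-(4-benzyloxyphenyl)-3-hydroxychroman-4-one (racemic; 2R,3R enantiomer drawn) | c1ccccc1COc1ccc([C@H]2Oc3c(ccc(OCc4ccccc4)c3OCc3ccccc3)C(=O)[C@@H]2O)cc1 | intermediate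
6 | 7,8-bis(benzyloxy)-2-(4-benzyloxyphenyl)-3-hydroxy-4H-chromen-4-one (7,8,4'-tri-O-benzylflavonol) | O=c1c(O)c(-c2ccc(OCc3ccccc3)cc2)oc2c(OCc3ccccc3)c(OCc3ccccc3)ccc12 | intermediate
7 | (2R,3S)-7,8-bis(benzyloxy)-2-(4-benzyloxyphenyl)-3-hydroxychroman-4-one (2,3-cis ketol) | c1ccccc1COc1ccc([C@H]2Oc3c(ccc(OCc4ccccc4)c3OCc3ccccc3)C(=O)[C@H]2O)cc1 | intermediate
8 | (2R,3R,4R)-7,8,4'-tris(benzyloxy)flavan-3,4-diol (2,3-cis-3,4-cis) | c1ccccc1COc1ccc([C@H]2Oc3c(ccc(OCc4ccccc4)c3OCc3ccccc3)[C@@H](O)[C@H]2O)cc1 | intermediate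
9 | (2R,3R,4R)-6-bromo-7,8,4'-tris(benzyloxy)flavan-3,4-diol | c1ccccc1COc1ccc([C@H]2Oc3c(cc(Br)c(OCc4ccccc4)c3OCc3ccccc3)[C@@H](O)[C@H]2O)cc1 | intermediate
10 | 6-bromo-7,8,4'-tris(benzyloxy)-2,3-cis-3,4-cis-flavan-3,4-diyl cyclic carbonate (configuration as in 9) | c1ccccc1COc1ccc([C@H]2Oc3c(cc(Br)c(OCc4ccccc4)c3OCc3ccccc3)[C@@H](OC(=O)O5)[C@H]25)cc1 | intermediate
11 | 3,4-cyclic sulfite of 9 (two epimers at sulfur) | c1ccccc1COc1ccc([C@H]2Oc3c(cc(Br)c(OCc4ccccc4)c3OCc3ccccc3)[C@@H](OS(=O)O5)[C@H]25)cc1 | intermediate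
12 | 3,4-cyclic sulfate of 9 (configuration as in 9) | c1ccccc1COc1ccc([C@H]2Oc3c(cc(Br)c(OCc4ccccc4)c3OCc3ccccc3)[C@@H](OS(=O)(=O)O5)[C@H]25)cc1 | intermediate
13 | tetrabutylammonium (2R,3S,4S)-4-benzoyloxy-6-bromo-7,8,4'-tris(benzyloxy)flavan-3-yl sulfate (3,4-trans) | c1ccccc1COc1ccc([C@H]2Oc3c(cc(Br)c(OCc4ccccc4)c3OCc3ccccc3)[C@H](OC(=O)c4ccccc4)[C@H]2OS(=O)(=O)[O-])cc1.CCCC[N+](CCCC)(CCCC)CCCC | intermediate
14 | (2R,3S,4S)-6-bromo-7,8,4'-tris(benzyloxy)-3-hydroxyflavan-4-yl benzoate (2,3-cis-3,4-trans) | c1ccccc1COc1ccc([C@H]2Oc3c(cc(Br)c(OCc4ccccc4)c3OCc3ccccc3)[C@H](OC(=O)c4ccccc4)[C@H]2O)cc1 | intermediate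
15 | (2R,3S,4S)-3-acetoxy-6-bromo-7,8,4'-tris(benzyloxy)flavan-4-yl benzoate | c1ccccc1COc1ccc([C@H]2Oc3c(cc(Br)c(OCc4ccccc4)c3OCc3ccccc3)[C@H](OC(=O)c4ccccc4)[C@H]2OC(C)=O)cc1 | intermediate
16 | (2R,3S,4S)-3-acetoxy-7,8,4'-tris(benzyloxy)-6-(4,4,5,5-tetramethyl-1,3,2-dioxaborolan-2-yl)flavan-4-yl benzoate | c1ccccc1COc1ccc([C@H]2Oc3c(cc(B6OC(C)(C)C(C)(C)O6)c(OCc4ccccc4)c3OCc3ccccc3)[C@H](OC(=O)c4ccccc4)[C@H]2OC(C)=O)cc1 | intermediate
17 | protected C6–C6' biflavan (all-cis half as 3,4-cyclic carbonate; 3,4-trans half as 3-O-acetate 4-O-benzoate; six benzyl ethers) | c1ccccc1COc1ccc([C@H]2Oc3c(cc(-c4cc5c(c(OCc6ccccc6)c4OCc4ccccc4)O[C@H](c4ccc(OCc6ccccc6)cc4)[C@H](OC(C)=O)[C@H]5OC(=O)c4ccccc4)c(OCc4ccccc4)c3OCc3ccccc3)[C@@H](OC(=O)O6)[C@H]26)cc1 | intermediate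
18 | 7,8,4',7',8',4''-hexakis(benzyloxy)-6,6'-biflavan-3,4,3',4'-tetraol, (2R,3R,4R) and (2R,3R,4S) halves | c1ccccc1COc1ccc([C@H]2Oc3c(cc(-c4cc5c(c(OCc6ccccc6)c4OCc4ccccc4)O[C@H](c4ccc(OCc6ccccc6)cc4)[C@H](O)[C@H]5O)c(OCc4ccccc4)c3OCc3ccccc3)[C@@H](O)[C@H]2O)cc1 | intermediate
19 | CNP0121763.1, (2R,3R,4R)-6-[(2R,3R,4S)-3,4,7,8-tetrahydroxy-2-(4-hydroxyphenyl)chroman-6-yl]-2-(4-hydroxyphenyl)chroman-3,4,7,8-tetraol | Oc1ccc([C@H]2Oc3c(cc(-c4cc5c(c(O)c4O)O[C@H](c4ccc(O)cc4)[C@H](O)[C@H]5O)c(O)c3O)[C@@H](O)[C@H]2O)cc1 | target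

**Step count**
Total step count: 13. Longest linear sequence: 12 steps (steps 1 to 5 and 7 to 13; step 6 is the one-step side branch).

**Steps most likely to fail**

1. Step 4 (proposed new method). The chelating flavonolate may sequester the ruthenium centre, the reduction may stall at the ketol with epimerisation at C3, or enantiofacial discrimination at the tetrasubstituted enol double bond may be poor. Fallback with known chemistry, setting out from 6 and coming back at 8: heterogeneous hydrogenation of 6 over W-2 Raney nickel (H2, 50 bar, EtOH/dioxane, 40 °C), the established way from flavonols to racemic 2,3-cis-3,4-cis diols and normally tolerant of aryl benzyl ethers at this temperature, should give 8 as the racemate with its antipode (2S,3S,4S)-7,8,4'-tris(benzyloxy)flavan-3,4-diol F1. Preparative HPLC on an amylose carbamate chiral stationary phase then separates 8 from F1, and 8 re-enters at step 5.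

2. Step 7 (with step 8). The electron-rich benzylic C4–O bond of the sulfite or sulfate may ionise and eliminate, RuO4 may over-oxidise benzyl ethers or arenes, and in the opening benzoate may attack C3. Fallback setting out from 9 and coming back at 14: a Mitsunobu reaction on the unprotected cis-diol (PPh3, DIAD, PhCO2H, THF, 0 °C) should displace the more readily activated benzylic C4 hydroxyl by benzoate with inversion and give the trans hydroxy benzoate 14 directly. No sulfur intermediates or oxidant are involved, and no compound outside the list is made (F0).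

3. Step 11. Oxidative addition into the electron-rich bromide may be slow, the ortho-alkoxy boronate may protodeboronate, and the aqueous base may strip carbonate or esters. Fallback setting out from 15 and coming back at 17: stannylation of 15 (Me3SnSnMe3, Pd(PPh3)4, toluene, 100 °C) should give (2R,3S,4S)-3-acetoxy-7,8,4'-tris(benzyloxy)-6-(trimethylstannyl)flavan-4-yl benzoate F2. A Stille coupling of F2 with bromide 10 (Pd(PPh3)4, CuI, DMF, 80 °C, no base and no water) then forms the C6–C6' bond of 17.

**Further compounds**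
F1 | step 4 | (2S,3S,4S)-7,8,4'-tris(benzyloxy)flavan-3,4-diol (antipode of 8) | c1ccccc1COc1ccc([C@@H]2Oc3c(ccc(OCc4ccccc4)c3OCc3ccccc3)[C@H](O)[C@@H]2O)cc1
F0 | step 7 | none | none
F2 | step 11 | (2R,3S,4S)-3-acetoxy-7,8,4'-tris(benzyloxy)-6-(trimethylstannyl)flavan-4-yl benzoate | c1ccccc1COc1ccc([C@H]2Oc3c(cc([Sn](C)(C)C)c(OCc4ccccc4)c3OCc3ccccc3)[C@H](OC(=O)c4ccccc4)[C@H]2OC(C)=O)cc1
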